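**Strategy.** Everything rests on the C5–C1′ branch point of the carbocycle (C4a, C5, C6, C7, C8, C8a): C5 carries an exocyclic carbon next to the ring-fusion carbon C4a. A cis-fused cyclohepta[b]pyridin-5-one, made from an L-alanine-derived amine and cycloheptane-1,3-dione, is therefore given a diazo group at its C6 methylene and ring-contracted by a photochemical Wolff rearrangement. In one operation C4a migrates with retention, the seven-membered ring becomes the cyclohexane, the ring carbonyl is expelled as the ester carbon C1′ and the all-cis C4a/C5/C8a array is set. Methylenation, cross-metathesis with an (R)-oct-1-en-5-ol unit, hydrogenation, acylation and deprotection complete lepadin H.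

Key step: step 9

Remark: the target is read as (2S,3R,4aS,5S,8aR,5′R) with decahydroquinoline numbering and side chain C1′–C8′; the seven-membered precursors use cyclohepta[b]pyridine numbering (C5 ketone carbon, C6 its CH2 neighbour, C9a the N-bearing fusion carbon). The cross-metathesis should give an E/Z mixture; 20 is drawn as E and both isomers give 21.

**Step 1**
Reactants: 1 tert-butyl [(2S)-1-[methoxy(methyl)amino]-1-oxopropan-2-yl]carbamate (Boc-L-alanine N-methoxy-N-methylamide)
Product: 2 tert-butyl [(2S)-4-chloro-3-oxobutan-2-yl]carbamate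
Conditions: ICH2Cl, MeLi·LiBr (excess), THF/Et2O, −78 °C; aq. NH4Cl
Reagents that add atoms: chloroiodomethane, ClCI
Why: Acyl substitution of the Weinreb amide by chloromethyllithium generated in situ (carbenoid homologation) stops at the chelated tetrahedral intermediate, so no over-addition occurs and the L-alanine stereocentre is not touched.

**Step 2**
Reactants: 2 tert-butyl [(2S)-4-chloro-3-oxobutan-2-yl]carbamate
Product: 3 tert-butyl [(2S,3S)-4-chloro-3-hydroxybutan-2-yl]carbamate (anti chlorohydrin)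
Conditions: Al(OiPr)3, iPrOH, 50 °C
Reagents that add atoms: none
Why: Meerwein–Ponndorf–Verley reduction through an aluminium chelate of ketone oxygen and carbamate (chelation control) should deliver hydride anti to the methyl group and give the anti (2S,3S) chlorohydrin, as is typical for N-carbamoyl α-amino chloromethyl ketones.

**Step 3**
Reactants: 3 tert-butyl [(2S,3S)-4-chloro-3-hydroxybutan-2-yl]carbamate
Product: 4 tert-butyl [(2S,3S)-3-(benzyloxy)-4-chlorobutan-2-yl]carbamate
Conditions: 2-benzyloxy-1-methylpyridinium triflate, MgO, PhCF3, 83 °C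
Reagents that add atoms: 2-benzyloxy-1-methylpyridinium triflate, C[n+]1ccccc1OCc1ccccc1.[O-]S(=O)(=O)C(F)(F)F
Why: Benzyl transfer from the pyridinium salt under near-neutral conditions (O-benzylation) etherifies the secondary alcohol without forming the alkoxide that would close the chlorohydrin to an epoxide and without harming the Boc group.

**Step 4**
Reactants: 4 tert-butyl [(2S,3S)-3-(benzyloxy)-4-chlorobutan-2-yl]carbamate
Product: 5 (2S,3S)-3-(benzyloxy)-4-chlorobutan-2-aminium chloride
Conditions: 4 M HCl, dioxane, rt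
Reagents that add atoms: hydrogen chloride, Cl
Why: Acidolysis of the tert-butyl carbamate (Boc cleavage) gives the primary amine as its hydrochloride, which keeps the γ-chloro amine from cyclising before use.

**Step 5**
Reactants: 5 (2S,3S)-3-(benzyloxy)-4-chlorobutan-2-aminium chloride; 6 cycloheptane-1,3-dione
Product: 8 (2S,3R)-3-(benzyloxy)-2-methyl-1,2,3,4,6,7,8,9-octahydro-5H-cyclohepta[b]pyridin-5-one, via open-chain enaminone 7 (not isolated)
Conditions: Et3N, 4 Å MS, MeCN, 50 °C; then NaI (cat.), reflux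
Reagents that add atoms: none
Why: Condensation of the amine with the 1,3-dione gives the vinylogous amide, whose nucleophilic α-carbon then displaces the primary chloride (Finkelstein-assisted) in a 6-exo-tet intramolecular C-alkylation, N- and O-alkylation being excluded because they would need four- and eight-membered rings.

**Step 6**
Reactants: 8 (2S,3R)-3-(benzyloxy)-2-methyl-1,2,3,4,6,7,8,9-octahydro-5H-cyclohepta[b]pyridin-5-one
Product: 9 (2S,3R,4aR,9aR)-3-(benzyloxy)-2-methyldecahydro-5H-cyclohepta[b]pyridin-5-one (cis-fused; H-2, H-4a and H-9a on one face, methyl on the other)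
Conditions: H2 (50 psi), Pt/C, AcOH, rt
Reagents that add atoms: none
Why: Heterogeneous catalytic hydrogenation of the tetrasubstituted vinylogous amide should add both hydrogens cis from the face opposite the C2 methyl group, which gives the cis ring fusion with H-9a cis to H-2, and platinum is chosen because it should leave the benzyl ether in place.

**Step 7**
Reactants: 9 (2S,3R,4aR,9aR)-3-(benzyloxy)-2-methyldecahydro-5H-cyclohepta[b]pyridin-5-one
Product: 10 tert-butyl (2S,3R,4aR,9aR)-3-(benzyloxy)-2-methyl-5-oxodecahydro-1H-cyclohepta[b]pyridine-1-carboxylate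
Conditions: Boc2O, iPr2NEt, THF, 60 °C
Reagents that add atoms: di-tert-butyl dicarbonate, CC(C)(C)OC(=O)OC(=O)OC(C)(C)C
Why: N-Boc protection of the secondary amine blocks the nitrogen for the base and acylation steps, and the A(1,3) strain of the carbamate makes the cis ring fusion the thermodynamically preferred one at the enolisable C4a.

**Step 8**
Reactants: 10 tert-butyl (2S,3R,4aR,9aR)-3-(benzyloxy)-2-methyl-5-oxodecahydro-1H-cyclohepta[b]pyridine-1-carboxylate
Product: 12 tert-butyl (2S,3R,4aR,9aR)-3-(benzyloxy)-6-diazo-2-methyl-5-oxodecahydro-1H-cyclohepta[b]pyridine-1-carboxylate, via 6-trifluoroacetyl ketone 11 (not isolated)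
Conditions: LiHMDS, THF, −78 °C; CF3CO2CH2CF3; then MsN3, Et3N, H2O, MeCN, rt
Reagents that add atoms: methanesulfonyl azide, CS(=O)(=O)N=[N+]=[N-]
Why: Kinetic deprotonation at the C6 methylene, trifluoroacetylation and deacylative diazo transfer (Regitz-type) place the diazo group on the only α-CH2 and avoid enolisation toward C4a, which would expel the β-carbamate.

**Step 9**
Reactants: 12 tert-butyl (2S,3R,4aR,9aR)-3-(benzyloxy)-6-diazo-2-methyl-5-oxodecahydro-1H-cyclohepta[b]pyridine-1-carboxylate
Product: 14 1-tert-butyl 5-methyl (2S,3R,4aS,5S,8aR)-3-(benzyloxy)-2-methyloctahydroquinoline-1,5(2H)-dicarboxylate, via ring-contracted ketene 13 (not isolated)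
Conditions: hν (medium-pressure Hg lamp, Pyrex, λ > 300 nm), MeOH, rt
Reagents that add atoms: methanol, CO
Why: Irradiation of the cyclic α-diazo ketone, whose diazo and carbonyl groups are locked s-Z by the ring, expels N2 with concerted 1,2-shift of C4a from the carbonyl carbon to the diazo carbon (Wolff rearrangement), and methanol adds to the ring-contracted ketene 13 to give the methyl ester. The closest known reaction type is the photochemical Wolff ring contraction of cyclic 2-diazo ketones such as 2-diazocycloheptanone to cyclohexanecarboxylates. The cyclohexane ring is closed by this 1,2-alkyl shift, which forms the C4a–C5 bond while the former ketone carbon leaves the ring as the ester carbon C1′, so the seven-membered ring contracts to six. C4a migrates with retention and is no longer α to a carbonyl afterwards, which fixes the cis ring fusion; the new centre C5 is set when the ester enol is protonated from the β face, because in the N-Boc conformer (C2-methyl and C8a–C8 axial by A(1,3) strain) the C4 methylene stands axial on the carbocycle and blocks the α face, and the resulting equatorial ester should also be the more stable epimer. The step needs rearrangement to beat carbene O–H insertion and 1,2-hydride shift, which the s-Z geometry secures, and it needs a single regiochemistry, which is secured because only C4a can migrate.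

**Step 10**
Reactants: 14 1-tert-butyl 5-methyl (2S,3R,4aS,5S,8aR)-3-(benzyloxy)-2-methyloctahydroquinoline-1,5(2H)-dicarboxylate
Product: 15 tert-butyl (2S,3R,4aS,5S,8aR)-3-(benzyloxy)-5-formyl-2-methyloctahydroquinoline-1(2H)-carboxylate
Conditions: DIBAL-H, CH2Cl2, −78 °C; Rochelle salt
Reagents that add atoms: none
Why: Partial reduction of the methyl ester with DIBAL-H at −78 °C stops at the aluminium hemiacetal, which gives the aldehyde on work-up, and C5 should keep its configuration because any enol is reprotonated from the same open β face.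

**Step 11**
Reactants: 15 tert-butyl (2S,3R,4aS,5S,8aR)-3-(benzyloxy)-5-formyl-2-methyloctahydroquinoline-1(2H)-carboxylate
Product: 16 tert-butyl (2S,3R,4aS,5R,8aR)-3-(benzyloxy)-5-ethenyl-2-methyloctahydroquinoline-1(2H)-carboxylate
Conditions: Ph3PCH3Br, KOtBu, THF, 0 °C; then 15, −78 → 0 °C
Reagents that add atoms: methyltriphenylphosphonium bromide, C[P+](c1ccccc1)(c1ccccc1)c1ccccc1.[Br-]
Why: Wittig methylenation with methylenetriphenylphosphorane converts the aldehyde into the terminal alkene at low temperature, fast enough to outrun α-epimerisation.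

**Step 12**
Reactants: 17 (R)-2-propyloxirane
Product: 18 (R)-oct-1-en-5-ol
Conditions: allylMgBr, CuI (10 mol %), THF, −30 → 0 °C; aq. NH4Cl
Reagents that add atoms: allylmagnesium bromide, C=CC[Mg]Br
Why: Copper-catalysed SN2 opening of the terminal epoxide at its CH2 carbon by the allyl Grignard reagent leaves the stereocentre untouched and gives the (R) alcohol that carries C2′–C8′ of the side chain.

**Step 13**
Reactants: 18 (R)-oct-1-en-5-ol
Product: 19 (R)-tert-butyldimethyl(oct-1-en-5-yloxy)silane
Conditions: TBSCl, imidazole, DMF, rt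
Reagents that add atoms: tert-butyldimethylsilyl chloride, CC(C)(C)[Si](C)(C)Cl
Why: Silylation of the secondary alcohol (TBS protection) masks the C5′ hydroxyl so that only the C3 hydroxyl is free at the acylation stage.

**Step 14**
Reactants: 16 tert-butyl (2S,3R,4aS,5R,8aR)-3-(benzyloxy)-5-ethenyl-2-methyloctahydroquinoline-1(2H)-carboxylate; 19 (R)-tert-butyldimethyl(oct-1-en-5-yloxy)silane
Product: 20 tert-butyl (2S,3R,4aS,5R,8aR)-3-(benzyloxy)-5-[(1E,5R)-5-[(tert-butyldimethylsilyl)oxy]oct-1-en-1-yl]-2-methyloctahydroquinoline-1(2H)-carboxylate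
Conditions: (H2IMes)(PCy3)Cl2Ru=CHPh (5–10 mol %), 19 (3 equiv), CH2Cl2, 40 °C
Reagents that add atoms: none
Why: Olefin cross-metathesis between the α-branched vinyl group, which is slow to homodimerise, and an excess of the unhindered terminal alkene joins C1′ to C2′ with loss of ethene.

**Step 15**
Reactants: 20 tert-butyl (2S,3R,4aS,5R,8aR)-3-(benzyloxy)-5-[(1E,5R)-5-[(tert-butyldimethylsilyl)oxy]oct-1-en-1-yl]-2-methyloctahydroquinoline-1(2H)-carboxylate
Product: 21 tert-butyl (2S,3R,4aS,5S,8aR)-5-[(5R)-5-[(tert-butyldimethylsilyl)oxy]octyl]-3-hydroxy-2-methyloctahydroquinoline-1(2H)-carboxylate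
Conditions: H2 (1 atm), Pd(OH)2/C, EtOAc, rt
Reagents that add atoms: none
Why: Catalytic hydrogenation saturates the disubstituted alkene and hydrogenolysis cleaves the benzyl ether in the same operation, while the Boc and TBS groups are stable in ethyl acetate.

**Step 16**
Reactants: 21 tert-butyl (2S,3R,4aS,5S,8aR)-5-[(5R)-5-[(tert-butyldimethylsilyl)oxy]octyl]-3-hydroxy-2-methyloctahydroquinoline-1(2H)-carboxylate; 22 (2E,4E)-octa-2,4-dienoic acid
Product: 24 tert-butyl (2S,3R,4aS,5S,8aR)-5-[(5R)-5-[(tert-butyldimethylsilyl)oxy]octyl]-2-methyl-3-{[(2E,4E)-octa-2,4-dienoyl]oxy}octahydroquinoline-1(2H)-carboxylate, via O-acylisourea 23 (not isolated)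
Conditions: DCC, DMAP (cat.), CH2Cl2, 0 °C → rt
Reagents that add atoms: none
Why: Steglich esterification (carbodiimide activation, DMAP acyl transfer) acylates the only free hydroxyl group, the nitrogen being blocked as its carbamate, and the mild conditions should preserve the E,E geometry of the dienoate.

**Step 17**
Reactants: 24 tert-butyl (2S,3R,4aS,5S,8aR)-5-[(5R)-5-[(tert-butyldimethylsilyl)oxy]octyl]-2-methyl-3-{[(2E,4E)-octa-2,4-dienoyl]oxy}octahydroquinoline-1(2H)-carboxylate
Product: 25 lepadin H, (2S,3R,4aS,5S,8aR)-5-[(5R)-5-hydroxyoctyl]-2-methyldecahydroquinolin-3-yl (2E,4E)-octa-2,4-dienoate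
Conditions: TFA/CH2Cl2/H2O (10:10:1), 0 °C → rt; aq. NaHCO3
Reagents that add atoms: none
Why: Aqueous trifluoroacetic acid cleaves the Boc carbamate and the secondary TBS ether in one acidolysis while the dienoate ester and the protonated amine are inert, so basic work-up should release the free base.

**Compound list**

1 | tert-butyl [(2S)-1-[methoxy(methyl)amino]-1-oxopropan-2-yl]carbamate | C[C@H](NC(=O)OC(C)(C)C)C(=O)N(C)OC | starting material
2 | tert-butyl [(2S)-4-chloro-3-oxobutan-2-yl]carbamate | C[C@H](NC(=O)OC(C)(C)C)C(=O)CCl | intermediate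
3 | tert-butyl [(2S,3S)-4-chloro-3-hydroxybutan-2-yl]carbamate | C[C@H](NC(=O)OC(C)(C)C)[C@H](O)CCl | intermediate
4 | tert-butyl [(2S,3S)-3-(benzyloxy)-4-chlorobutan-2-yl]carbamate | C[C@H](NC(=O)OC(C)(C)C)[C@H](OCc1ccccc1)CCl | intermediate
5 | (2S,3S)-3-(benzyloxy)-4-chlorobutan-2-aminium chloride | C[C@H]([NH3+])[C@H](OCc1ccccc1)CCl.[Cl-] | intermediate
6 | cycloheptane-1,3-dione | O=C1CCCCC(=O)C1 | starting material
7 | 3-{[(2S,3S)-3-(benzyloxy)-4-chlorobutan-2-yl]amino}cyclohept-2-en-1-one | C[C@H](NC1=CC(=O)CCCC1)[C@H](OCc2ccccc2)CCl | intermediate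
8 | (2S,3R)-3-(benzyloxy)-2-methyl-1,2,3,4,6,7,8,9-octahydro-5H-cyclohepta[b]pyridin-5-one | C[C@@H]1NC2=C(C[C@H]1OCc3ccccc3)C(=O)CCCC2 | intermediate
9 | (2S,3R,4aR,9aR)-3-(benzyloxy)-2-methyldecahydro-5H-cyclohepta[b]pyridin-5-one | C[C@@H]1N[C@@H]2CCCCC(=O)[C@@H]2C[C@H]1OCc3ccccc3 | intermediate
10 | tert-butyl (2S,3R,4aR,9aR)-3-(benzyloxy)-2-methyl-5-oxodecahydro-1H-cyclohepta[b]pyridine-1-carboxylate | C[C@@H]1N(C(=O)OC(C)(C)C)[C@@H]2CCCCC(=O)[C@@H]2C[C@H]1OCc3ccccc3 | intermediate
11 | tert-butyl (2S,3R,4aR,9aR)-3-(benzyloxy)-2-methyl-5-oxo-6-(trifluoroacetyl)decahydro-1H-cyclohepta[b]pyridine-1-carboxylate (C6 unassigned, enolised) | C[C@@H]1N(C(=O)OC(C)(C)C)[C@@H]2CCCC(C(=O)C(F)(F)F)C(=O)[C@@H]2C[C@H]1OCc3ccccc3 | intermediate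
12 | tert-butyl (2S,3R,4aR,9aR)-3-(benzyloxy)-6-diazo-2-methyl-5-oxodecahydro-1H-cyclohepta[b]pyridine-1-carboxylate | C[C@@H]1N(C(=O)OC(C)(C)C)[C@@H]2CCCC(=[N+]=[N-])C(=O)[C@@H]2C[C@H]1OCc3ccccc3 | intermediate
13 | tert-butyl (2S,3R,4aS,8aR)-3-(benzyloxy)-2-methyl-5-(oxomethylidene)octahydroquinoline-1(2H)-carboxylate (ketene) | C[C@@H]1N(C(=O)OC(C)(C)C)[C@@H]2CCCC(=C=O)[C@@H]2C[C@H]1OCc3ccccc3 | intermediate
14 | 1-tert-butyl 5-methyl (2S,3R,4aS,5S,8aR)-3-(benzyloxy)-2-methyloctahydroquinoline-1,5(2H)-dicarboxylate | C[C@@H]1N(C(=O)OC(C)(C)C)[C@@H]2CCC[C@H](C(=O)OC)[C@@H]2C[C@H]1OCc3ccccc3 | intermediate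
15 | tert-butyl (2S,3R,4aS,5S,8aR)-3-(benzyloxy)-5-formyl-2-methyloctahydroquinoline-1(2H)-carboxylate | C[C@@H]1N(C(=O)OC(C)(C)C)[C@@H]2CCC[C@H](C=O)[C@@H]2C[C@H]1OCc3ccccc3 | intermediate
16 | tert-butyl (2S,3R,4aS,5R,8aR)-3-(benzyloxy)-5-ethenyl-2-methyloctahydroquinoline-1(2H)-carboxylate | C[C@@H]1N(C(=O)OC(C)(C)C)[C@@H]2CCC[C@H](C=C)[C@@H]2C[C@H]1OCc3ccccc3 | intermediate
17 | (R)-2-propyloxirane | CCC[C@@H]1CO1 | starting material
18 | (R)-oct-1-en-5-ol | C=CCC[C@H](O)CCC | intermediate
19 | (R)-tert-butyldimethyl(oct-1-en-5-yloxy)silane | C=CCC[C@H](O[Si](C)(C)C(C)(C)C)CCC | intermediate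
20 | tert-butyl (2S,3R,4aS,5R,8aR)-3-(benzyloxy)-5-[(1E,5R)-5-[(tert-butyldimethylsilyl)oxy]oct-1-en-1-yl]-2-methyloctahydroquinoline-1(2H)-carboxylate | C[C@@H]1N(C(=O)OC(C)(C)C)[C@@H]2CCC[C@H](/C=C/CC[C@H](O[Si](C)(C)C(C)(C)C)CCC)[C@@H]2C[C@H]1OCc3ccccc3 | intermediate
21 | tert-butyl (2S,3R,4aS,5S,8aR)-5-[(5R)-5-[(tert-butyldimethylsilyl)oxy]octyl]-3-hydroxy-2-methyloctahydroquinoline-1(2H)-carboxylate | C[C@@H]1N(C(=O)OC(C)(C)C)[C@@H]2CCC[C@H](CCCC[C@H](O[Si](C)(C)C(C)(C)C)CCC)[C@@H]2C[C@H]1O | intermediate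
22 | (2E,4E)-octa-2,4-dienoic acid | CCC/C=C/C=C/C(=O)O | starting material
23 | N,N′-dicyclohexyl-O-[(2E,4E)-octa-2,4-dienoyl]isourea | CCC/C=C/C=C/C(=O)OC(NC1CCCCC1)=NC1CCCCC1 | intermediate
24 | tert-butyl (2S,3R,4aS,5S,8aR)-5-[(5R)-5-[(tert-butyldimethylsilyl)oxy]octyl]-2-methyl-3-{[(2E,4E)-octa-2,4-dienoyl]oxy}octahydroquinoline-1(2H)-carboxylate | C[C@@H]1N(C(=O)OC(C)(C)C)[C@@H]2CCC[C@H](CCCC[C@H](O[Si](C)(C)C(C)(C)C)CCC)[C@@H]2C[C@H]1OC(=O)/C=C/C=C/CCC | intermediate
25 | lepadin H, (2S,3R,4aS,5S,8aR)-5-[(5R)-5-hydroxyoctyl]-2-methyldecahydroquinolin-3-yl (2E,4E)-octa-2,4-dienoate | C[C@@H]1N[C@@H]2CCC[C@H](CCCC[C@H](O)CCC)[C@@H]2C[C@H]1OC(=O)/C=C/C=C/CCC | target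

**Totals.** Total step count: 17. Longest linear sequence: 15 steps (steps 1–11 and 14–17); steps 12–13 make the side-chain alkene separately.

**Steps most likely to fail**

Step 9. Carbene side reactions (O–H insertion into methanol, 1,2-hydride shift to an enone) or poor facial control in the protonation of the ketene adduct could erode the contraction. The fallback contracts the ring by a semipinacol (Tiffeneau-type) rearrangement instead. It sets out from ketone 10: the kinetic lithium enolate is brominated with NBS to the 6-bromo ketone F1, NaBH4 reduces this to the bromohydrin F2, and the magnesium alkoxide of F2 (i-PrMgCl, toluene, warming) should undergo 1,2-shift of C4a from C5 to C6 with loss of bromide. This gives the ring-contracted aldehyde directly, so the route is rejoined at 15.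

Step 6. Poor facial selectivity, over-reduction of the ketone or saturation of the benzyl ring could spoil the hydrogenation.

Step 14. The hindered vinyl group may fail to enter the catalytic cycle, or homodimerisation of 19 may dominate. The fallback makes the C1′–C2′ bond by Julia–Kocienski olefination. It sets out from 19: ozonolysis with NaBH4 work-up gives (4R)-4-[(tert-butyldimethylsilyl)oxy]heptan-1-ol F3, Mitsunobu reaction with 1-phenyl-1H-tetrazole-5-thiol gives the sulfide F4, and Mo(VI)/H2O2 oxidation gives the sulfone F5. The potassium anion of F5 (KHMDS, DME, −60 °C) is condensed with aldehyde 15, which skips step 11, and the route is rejoined at 20.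

**Further compounds**

F1 | step 9 | tert-butyl (2S,3R,4aR,9aR)-3-(benzyloxy)-6-bromo-2-methyl-5-oxodecahydro-1H-cyclohepta[b]pyridine-1-carboxylate (C6 epimers) | C[C@@H]1N(C(=O)OC(C)(C)C)[C@@H]2CCCC(Br)C(=O)[C@@H]2C[C@H]1OCc3ccccc3
F2 | step 9 | tert-butyl (2S,3R,4aR,9aR)-3-(benzyloxy)-6-bromo-5-hydroxy-2-methyldecahydro-1H-cyclohepta[b]pyridine-1-carboxylate (C5/C6 isomers) | C[C@@H]1N(C(=O)OC(C)(C)C)[C@@H]2CCCC(Br)C(O)[C@@H]2C[C@H]1OCc3ccccc3
F3 | step 14 | (4R)-4-[(tert-butyldimethylsilyl)oxy]heptan-1-ol | OCCC[C@H](O[Si](C)(C)C(C)(C)C)CCC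
F4 | step 14 | 5-({(4R)-4-[(tert-butyldimethylsilyl)oxy]heptyl}sulfanyl)-1-phenyl-1H-tetrazole | c1ccccc1-n1nnnc1SCCC[C@H](O[Si](C)(C)C(C)(C)C)CCC
F5 | step 14 | 5-({(4R)-4-[(tert-butyldimethylsilyl)oxy]heptyl}sulfonyl)-1-phenyl-1H-tetrazole | c1ccccc1-n1nnnc1S(=O)(=O)CCC[C@H](O[Si](C)(C)C(C)(C)C)CCC
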